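**Assumption:** the ketal-bearing enone is taken to show the same facial preference with the (S,R,R) Cu/phosphoramidite catalyst as cyclohex-2-enone, which gives (S)-3-alkylcyclohexanones. If it were reversed, the (R,S,S) ligand would be used with nothing else changed.

## Retrosynthetic overview

(Quinoline numbering; ring A = pyridone, ring B = carbocycle; the single stereocentre is C5, which is S.)

- The C8 ketone comes from a dioxolane, and ring A is closed last from a 1,3,5-triketone and ammonia (N1–C2 and N1–C8a bonds) on a preformed ring B.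
- The triketone comes from a β-diketone dianion and an acetyl Weinreb amide (C2–C3 bond); the β-diketone comes from a Claisen condensation of the ring ketone with methyl methoxyacetate (C4–C4a bond).
- The chiral ring ketone comes from a Cu-catalysed asymmetric conjugate addition of a 5-phenylpentylzinc reagent to a cyclohexenone whose α'-carbon already carries the future C8 carbonyl as a ketal; this step sets C5.
- The enone comes from cyclohexane-1,2-dione by mono-ketalisation and dehydrogenation. Ring B is bought; ring A is formed last.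

## Route

Step 1
Reactants: 1 cyclohexane-1,2-dione; 2 ethylene glycol
Product: 3 1,4-dioxaspiro[4.5]decan-6-one
Conditions: 2 (1.05 equiv), p-TsOH·H2O (5 mol%), benzene, reflux, Dean–Stark
Reagents that add atoms: none
Why: Acid-catalysed ketalisation with azeotropic water removal converts one carbonyl of the 1,2-dione into the dioxolane, and the remaining ketone, now flanked by the quaternary ketal carbon, resists a second ketalisation.

Step 2
Reactants: 3 1,4-dioxaspiro[4.5]decan-6-one
Product: 4 1,4-dioxaspiro[4.5]dec-7-en-6-one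
Conditions: 2-iodoxybenzoic acid (IBX, 1.5 equiv), DMSO/toluene (1:2), 70 °C
Reagents that add atoms: none
Why: IBX dehydrogenation of a ketone (Nicolaou) runs through the enol, and since 3 has only one enolisable α-position the C7=C8 enone is the only possible regioisomer.

Step 3
Reactants: 4 1,4-dioxaspiro[4.5]dec-7-en-6-one; 5 (5-bromopentyl)benzene
Product: 8 (8S)-8-(5-phenylpentyl)-1,4-dioxaspiro[4.5]decan-6-one, via (5-phenylpentyl)magnesium bromide 6 (not isolated), via bis(5-phenylpentyl)zinc 7 (not isolated)
Conditions: 5 (2.6 equiv), Mg, Et2O, rt; ZnCl2 (1.3 equiv), then 1,4-dioxane, filter; 4, Cu(OTf)2 (2 mol%), (S,R,R)-O,O'-(1,1'-binaphthyl-2,2'-diyl)-N,N-bis(1-phenylethyl)phosphoramidite (4 mol%), toluene, −30 °C; aq NH4Cl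
Reagents that add atoms: none
Why: Cu/phosphoramidite-catalysed asymmetric conjugate addition (Feringa) transfers the 5-phenylpentyl group from zinc to one enantiotopic face of the enone β-carbon, setting the future C5 centre as S in the same sense as the (S)-3-alkylcyclohexanones obtained from cyclohex-2-enone.

Step 4
Reactants: 8 (8S)-8-(5-phenylpentyl)-1,4-dioxaspiro[4.5]decan-6-one; 9 methyl 2-methoxyacetate
Product: 10 (8S)-7-(2-methoxyacetyl)-8-(5-phenylpentyl)-1,4-dioxaspiro[4.5]decan-6-one (C7 epimers/enol tautomers)
Conditions: NaH (2.5 equiv), 9 (1.5 equiv), THF, 0 → 65 °C; AcOH quench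
Reagents that add atoms: none
Why: In this crossed Claisen condensation the only enolisable α-carbon of 8 (C7) attacks the activated α-alkoxy ester and the equilibrium is pulled by deprotonation of the β-diketone, while the β-stereocentre is not enolisable and stays untouched.

Step 5
Reactants: 10 (8S)-7-(2-methoxyacetyl)-8-(5-phenylpentyl)-1,4-dioxaspiro[4.5]decan-6-one; 11 N-methoxy-N-methylacetamide
Product: 12 (8S)-7-(2-methoxy-3-oxobutanoyl)-8-(5-phenylpentyl)-1,4-dioxaspiro[4.5]decan-6-one (tautomer mixture, used crude)
Conditions: LDA (2.3 equiv), THF, −78 → 0 °C; 11 (1.2 equiv), −78 → 0 °C; AcOH/H2O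
Reagents that add atoms: none
Why: In this Harris-type γ-acylation the β-diketone dianion has a single γ-carbanion site (the CH2OMe carbon, the other side of the ring ketone being the ketal) which adds to the Weinreb amide to give a stable chelated adduct that releases the 1,3,5-triketone on workup.

Step 6
Reactants: 12 (8S)-7-(2-methoxy-3-oxobutanoyl)-8-(5-phenylpentyl)-1,4-dioxaspiro[4.5]decan-6-one
Product: 14 (5S)-3-methoxy-2-methyl-5-(5-phenylpentyl)-1,5,6,7-tetrahydroquinoline-4,8-dione, via pyridone ketal 13 (not isolated)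
Conditions: NH4OAc (10 equiv), EtOH, 80 °C; then 3 M aq HCl, 70 °C
Reagents that add atoms: ammonium acetate [NH4+].CC(=O)[O-]; water O
Why: Cyclocondensation of the 1,3,5-triketone with ammonia (4-pyridone synthesis) places N between the acetyl carbon and the ring carbonyl carbon to give aromatic ring A, and aqueous acid then hydrolyses the dioxolane to the C8 ketone under conditions that do not enolise the remote C5 centre.

## Compound list

1 | cyclohexane-1,2-dione | O=C1CCCCC1=O | starting material
2 | ethylene glycol (ethane-1,2-diol) | OCCO | starting material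
3 | 1,4-dioxaspiro[4.5]decan-6-one | O=C1CCCCC12OCCO2 | intermediate
4 | 1,4-dioxaspiro[4.5]dec-7-en-6-one | O=C1C=CCCC12OCCO2 | intermediate
5 | (5-bromopentyl)benzene | BrCCCCCc1ccccc1 | starting material
6 | (5-phenylpentyl)magnesium bromide | Br[Mg]CCCCCc1ccccc1 | intermediate
7 | bis(5-phenylpentyl)zinc | C(CCCCc1ccccc1)[Zn]CCCCCc1ccccc1 | intermediate
8 | (8S)-8-(5-phenylpentyl)-1,4-dioxaspiro[4.5]decan-6-one | O=C1C[C@@H](CCCCCc2ccccc2)CCC12OCCO2 | intermediate
9 | methyl 2-methoxyacetate | COCC(=O)OC | starting material
10 | (8S)-7-(2-methoxyacetyl)-8-(5-phenylpentyl)-1,4-dioxaspiro[4.5]decan-6-one (C7 not fixed, enolisable) | COCC(=O)C1C(=O)C2(OCCO2)CC[C@@H]1CCCCCc1ccccc1 | intermediate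
11 | N-methoxy-N-methylacetamide | CC(=O)N(C)OC | starting material
12 | (8S)-7-(2-methoxy-3-oxobutanoyl)-8-(5-phenylpentyl)-1,4-dioxaspiro[4.5]decan-6-one (C7 and the CH(OMe) carbon not fixed, enolisable) | CC(=O)C(OC)C(=O)C1C(=O)C2(OCCO2)CC[C@@H]1CCCCCc1ccccc1 | intermediate
13 | (5S)-3-methoxy-2-methyl-5-(5-phenylpentyl)-5,6,7,8-tetrahydroquinolin-4(1H)-one with C8 as its spiro-1,3-dioxolane (8,8-ethylenedioxy) | COc1c(C)[nH]c2c(c1=O)[C@@H](CCCCCc1ccccc1)CCC21OCCO1 | intermediate
14 | (5S)-3-methoxy-2-methyl-5-(5-phenylpentyl)-1,5,6,7-tetrahydroquinoline-4,8-dione | COc1c(C)[nH]c2c(c1=O)[C@@H](CCCCCc1ccccc1)CCC2=O | target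

## Summary

Total step count: 6.
Longest linear sequence: 6 steps (1 → 3 → 4 → 8 → 10 → 12 → 14). The organozinc reagent is made in the flask within step 3.

## Steps most likely to fail, with fallbacks

**Step 3 (enantioselective alkyl transfer to the ketal-bearing enone).** The fallback sets the centre by hydride transfer instead of alkyl transfer; it sets out from 4 and comes back at 8. Achiral CuBr·SMe2-catalysed addition of Grignard 6 to 4 in the presence of TMSCl (THF, −78 °C) gives racemic trimethyl{[8-(5-phenylpentyl)-1,4-dioxaspiro[4.5]dec-6-en-6-yl]oxy}silane F1. Saegusa–Ito oxidation (Pd(OAc)2, MeCN, rt) removes the stereocentre and gives the β-alkyl enone 8-(5-phenylpentyl)-1,4-dioxaspiro[4.5]dec-7-en-6-one F2. Asymmetric CuH conjugate reduction (Cu(OAc)2·H2O, the p-Tol-BINAP enantiomer that gives the S product, PMHS, toluene, 0 °C, then aqueous fluoride workup) delivers hydride to C8 and returns to 8.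

**Step 5 (dianion γ-acetylation).** The fallback replaces the intermolecular acylation by an intramolecular O→C acyl shift; it sets out from 10 and comes back at 12. O-Acetylation of 10 (Ac2O, Et3N, DMAP, CH2Cl2) gives the enol acetate (8S)-7-(2-methoxyacetyl)-8-(5-phenylpentyl)-1,4-dioxaspiro[4.5]dec-6-en-6-yl acetate F3. Treatment with t-BuOK in THF deprotonates the CH2OMe carbon, and the enolate takes over the acetyl group through a six-membered transition state (Baker–Venkataraman-type rearrangement), giving 12 after acidic workup.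

**Step 6 (N-cyclisation onto the hindered ring carbonyl, then ketal hydrolysis next to a protonated pyridone).** The fallback frees the ketone at the less basic pyrone stage and introduces nitrogen last; it sets out from 12 and comes back at 14. Aqueous acid (TFA/H2O or 6 M HCl in AcOH, 60 °C) cyclodehydrates the triketone and hydrolyses the dioxolane, giving the pyrone (5S)-3-methoxy-2-methyl-5-(5-phenylpentyl)-6,7-dihydro-4H-chromene-4,8(5H)-dione F4. Exchange of the ring oxygen for NH with aqueous NH3 in EtOH (sealed tube, 80 °C) gives 14 directly.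

## Further compounds

F1 | step 3 | trimethyl{[8-(5-phenylpentyl)-1,4-dioxaspiro[4.5]dec-6-en-6-yl]oxy}silane (racemic) | C[Si](C)(C)OC1=CC(CCCCCc2ccccc2)CCC12OCCO2
F2 | step 3 | 8-(5-phenylpentyl)-1,4-dioxaspiro[4.5]dec-7-en-6-one | O=C1C=C(CCCCCc2ccccc2)CCC12OCCO2
F3 | step 5 | (8S)-7-(2-methoxyacetyl)-8-(5-phenylpentyl)-1,4-dioxaspiro[4.5]dec-6-en-6-yl acetate | CC(=O)OC1=C(C(=O)COC)[C@@H](CCCCCc2ccccc2)CCC12OCCO2
F4 | step 6 | (5S)-3-methoxy-2-methyl-5-(5-phenylpentyl)-6,7-dihydro-4H-chromene-4,8(5H)-dione | COc1c(C)oc2c(c1=O)[C@@H](CCCCCc1ccccc1)CCC2=O
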